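## Analysis of the target

Target 33 is a labdane. Ring A (C1–C5, C10) and ring B (C5–C10) form a decalin whose ring B holds the tetrasubstituted C8=C9 alkene. C8 carries the C17 methyl group, and C9 carries the chain C11–C16, which ends in an (E)-3-methylbut-2-enoic acid unit (C13=C14, acid at C15). All five stereocentres sit in the saturated half: C3 (axial α-isovalerate), C4 (quaternary, C18 methyl α, C19 acyloxymethyl β), C5 (α-H), C6 (axial β-hydroxyl) and C10 (quaternary, C20 methyl β). This corresponds to (3R,4S,5R,6R,10S). C19, C20 and the C6 oxygen all stand axial on the β face, so the free 6β-hydroxyl is flanked by two syn-axial carbon groups, and C5–H is trans to C20. The sensitive points are two isovalerate esters next to a free hydroxyl (a 19→6 acyl shift is possible in base), an enoic acid whose E geometry must be kept, and a tetrasubstituted alkene that strong acid can move. The synthesis is hard because two quaternary stereocentres (C4 and C10) flank C5, and because exactly the most hindered of three hydroxyls must stay free. The strategy rests on the 1,4-relation of the C6 oxygen and the oxygenated C19 through C5 and C4. This dissonant pattern is met by polarity inversion: an acyl radical at C6 adds to C5, the β-carbon of a C4 ester enoate in ring A, and closes ring B. The C6 ketone so formed makes C5 epimerisable, and after reduction the 6β-oxygen and C19 close a γ-lactone that fixes the face on which C4 is methylated.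

## Retrosynthetic reasoning

**C13=C14 and the acid.** Target 33 is traced to allyl ester 32 and this to methyl ketone 31 by cutting the C13=C14 double bond. The cut is made here because the two carbons C14 and C15 can arrive last on a phosphonate, so that the acid never has to pass through hydride or enolate chemistry. The forward olefination must favour the E isomer, and the ester must be cleavable without touching the isovalerates.

**The two acyl C–O bonds.** Diester 31 is traced to triol ketone 30. The three hydroxyls of 30 differ strongly (primary C19, axial C3, and the 6β-hydroxyl syn-axial to C19 and C20), so no protecting group is needed for O6. The forward acylation has to stop at two esters.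

**Unmasking and the C19–O6 bond.** Triol 30 comes from diol 29 by loss of the silyl ether and the ketal, and 29 comes from lactone 28 by reduction. Opening the lactone reductively delivers the C19 alcohol and the 6β-hydroxyl in one step.

**C4–C18.** Lactone 28 is traced to 26 by removing the C18 methyl group. The methyl is added at this stage because the lactone bridge holds C19 on the β face, so an electrophile can only enter from the α face. This creates the quaternary C4 with the correct configuration.

**C9–C11.** Compound 26 is cut between C9 and C11 into enol triflate 23 and bromide 24. The C9 ketone left by the ring closure is the natural handle. The side chain arrives late as a masked methyl ketone, which keeps it out of the radical and enolate steps. The forward reaction is an sp2–sp3 coupling at a hindered tetrasubstituted carbon.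

**C6–H and the lactone acyl bond.** Triflate 23 comes from ketone 21, and 21 from diketo ester 19. The forward sequence must reduce C6 and not C9, deliver hydride from the α face, and bring the C4 ester to the β side so that it can close onto O6.

**C5–C6 (key disconnection).** Diketone 19 is cut between C5 and C6 to selenoester 17. No other bond of ring B lets the C6 and C19 oxygens be joined across a consonant polar step. The cut also removes two stereocentres from kinetic control, since C5 becomes epimerisable next to the new ketone.

**C7–C8.** Selenoester 17 comes from acid 16 and ester 15, and 15 is cut between C7 and C8 into ethyl ketone 12 and bromoacetate 13. Ketone 12 has a single enolisable position, so the alkylation is regiochemically unambiguous.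

**C9=O, C4–C19 and the enoate.** Ketone 12 comes from alkene 11 by oxidative cleavage, and 11 from enol triflate 10 by carbonylation, which puts C19 on C4 and makes C5 the acceptor carbon. Triflate 10 comes from silyl enol ether 8, whose double bond position is fixed by the way 8 is made.

**C9–C10.** Enol ether 8 is cut between C9 and C10 into enone 4 and but-1-yne 5. A conjugate addition under catalyst control creates the quaternary C10 and leaves the enolate exactly where the triflate is needed.

**C3–O.** Enone 4 is traced through alcohol 3 and racemic acetate 2 to enone 1 by α′-oxygenation and resolution. The C3 oxygen is thus carried from the first step.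

## Alternatives that were turned down

Alternative 1: Ring A is cut at C1–C10 and C4–C5 into (E)-penta-1,3-diene A1 and 2,6-dimethyl-1,4-benzoquinone A2. In the forward step a chiral cationic oxazaborolidine Lewis acid would select one of the two enantiotopic faces of a methyl-bearing double bond of A2 and give the cis-fused endo adduct A3.
- For: one step gives a decalin with the quaternary C10 set by the catalyst, the C17 methyl on C8 and oxygen at both C6 and C9.
- Against: A3 has only a methyl group and a hydrogen at C4 and no oxygen at C3. C4 is not enolisable, so C19 could only come in on the diene, and a doubly substituted diene terminus would hardly react. The C3 oxygen would need a regio- and face-selective reaction of C2=C3. The cis fusion must be inverted at C5, and the two enedione carbonyls must be told apart while C7=C8 is moved to C8=C9.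
- Comparison: this alternative is clearly stronger in step count to the bicycle and in catalytic control of C10. The chosen route needs ten steps and a resolution before ring B closes. In its place it offers a ring A that already carries the C3 oxygen and C19, and a lactone that sets the quaternary C4.

Alternative 2: Ring A is cut at C5–C10 and C3–C4, with ring B as the tether ring. On heating, a terminal silyloxydiene (C10=C1–C2=C3) would add across the C4=C5 alkene of an α-methylbutenolide and give tricyclic lactone A4.
- For: both rings, the lactone, both quaternary centres, the C3 oxygen, C5 and the side chain on C9 arise in one step. Only hydrogenation of C1=C2, lactone reduction, acylation and completion of the chain would remain.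
- Against: the diene terminus C10 is fully substituted and the dienophile is trisubstituted, so two quaternary carbons must form in one congested transition state. The geometry of C10=C1 decides the configuration of C10 and must be made selectively. The C6 stereocentre of the butenolide is the only control element, and the endo or exo course decides C3 and C10 against C4 and C5. The open-chain substrate with a labile enol ether is itself a demanding target.
- Comparison: this alternative is stronger in convergence and needs no late methylation or triflate coupling. The chosen strategy offers a ring closure between a CH carbon and an acyl carbon, stereocentres set by equilibration and not by transition-state geometry, and a precursor made from simple pieces.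

Alternative 3: Ring B is cut at C7–C8. A cationic phosphine complex of monovalent gold would activate a C8≡C9 alkyne on C10, C7 of a silyl enol ether would attack in the 6-endo-dig mode, and an electrophilic iodine source would convert the C9–gold bond into the iodide, giving A5.
- For: the tetrasubstituted C8=C9 alkene forms directly with an iodide at C9, a better coupling handle than the triflate of 23. C4 is already quaternary with C19 as a protected alcohol, so neither the ketone differentiation of step 12 nor the lactone methylation of step 15 is needed.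
- Against: C3, quaternary C4, C5 and quaternary C10 must all exist before the key step, with C5 wedged between two quaternary carbons. Closure at an internal alkyne can also go 5-exo, which would give a five-membered ring.
- Comparison: this alternative is stronger in the endgame. The chosen strategy asks much less of the precursor (one quaternary stereocentre and one carbinol on a cyclohexene), its ring size is fixed by the tether, and C4 is completed after ring closure with the lactone as template.

Key step: step 11

**Remarks on the chemistry**

- Bicyclic compounds are named with labdane numbering: C17 on C8, C18 and C19 on C4, C20 on C10. β is the face of the C20 methyl group.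
- C8 is formed without control in step 8 and is equilibrated in step 11, so 15–17 are carried as mixtures of C8 epimers and drawn without configuration at C8.
- Assumption: the lipase in step 2 hydrolyses the (R)-acetate faster, as the empirical model for secondary carbinols predicts when the enone carbon is the larger group. If the preference is reversed, the recovered (R)-acetate is deacetylated with a non-selective esterase and taken into step 3.

## Route

Step 1
Reactants: 1 3-methylcyclohex-2-en-1-one
Product: 2 racemic 6-acetoxy-3-methylcyclohex-2-en-1-one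
Conditions: Mn(OAc)3·2H2O, benzene, reflux (water separator)
Reagents that add atoms: manganese triacetate, CC(=O)[O-].CC(=O)[O-].CC(=O)[O-].[Mn+3]
Why: α′-Acetoxylation of an enone by trivalent manganese; the metal enolate forms on the saturated side of the carbonyl and takes up acetate at C6, which puts oxygen on the future C3.

Step 2
Reactants: 2 racemic 6-acetoxy-3-methylcyclohex-2-en-1-one
Product: 3 (R)-6-hydroxy-3-methylcyclohex-2-en-1-one
Conditions: lipase from Burkholderia cepacia (immobilised), phosphate buffer (pH 7)/t-BuOMe, 25 °C, stopped near half conversion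
Reagents that add atoms: none
Why: Enzymatic kinetic resolution by enantioselective ester hydrolysis, a known reaction of α′-acetoxy enones; the neutral medium should not racemise the α-ketol, and the unreacted (S)-enantiomer of 2 is removed by chromatography.

Step 3
Reactants: 3 (R)-6-hydroxy-3-methylcyclohex-2-en-1-one
Product: 4 (R)-6-[(tert-butyldimethylsilyl)oxy]-3-methylcyclohex-2-en-1-one
Conditions: TBSCl, imidazole, DMF, 0 °C → rt
Reagents that add atoms: tert-butyl(chloro)dimethylsilane, CC(C)(C)[Si](C)(C)Cl
Why: Standard silylation of a secondary alcohol; the silyl ether should survive all basic, radical and hydride steps up to step 17.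

Step 4
Reactants: 4 (R)-6-[(tert-butyldimethylsilyl)oxy]-3-methylcyclohex-2-en-1-one; 5 but-1-yne
Product: 8 (3S,6R)-3-(but-1-en-2-yl)-6-[(tert-butyldimethylsilyl)oxy]-3-methyl-1-[(triethylsilyl)oxy]cyclohex-1-ene, via alkenylalane 6 (not isolated), via aluminium enolate 7 (not isolated)
Conditions: 5, iBu2AlH, Ni(dppp)Cl2 (3 mol %), THF, 0 → 22 °C; then 4, Cu(OTf)2 (5 mol %), chiral sulfonate-bearing imidazolinium salt (carbene precursor, 5 mol %), THF, −30 → 0 °C; then Et3SiOTf, −78 → 0 °C
Reagents that add atoms: triethylsilyl trifluoromethanesulfonate, CC[Si](CC)(CC)OS(=O)(=O)C(F)(F)F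
Why: Nickel-catalysed α-selective hydroalumination gives the internal alkenylalane, which the chiral carbene–copper catalyst adds 1,4 to the β-methyl enone (catalytic enantioselective conjugate addition that creates a quaternary centre). The ligand enantiomer is chosen to deliver the alkenyl group to the face of C3 syn to the remote silyloxy group, whose own 1,4-bias is weak, so the catalyst should set the 3S centre (future C10). The silyl triflate traps the enolate with its double bond on the side of the new quaternary carbon.

Step 5
Reactants: 8 (3S,6R)-3-(but-1-en-2-yl)-6-[(tert-butyldimethylsilyl)oxy]-3-methyl-1-[(triethylsilyl)oxy]cyclohex-1-ene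
Product: 10 (3S,6R)-3-(but-1-en-2-yl)-6-[(tert-butyldimethylsilyl)oxy]-3-methylcyclohex-1-en-1-yl trifluoromethanesulfonate, via lithium enolate 9 (not isolated)
Conditions: MeLi, THF, 0 °C → rt; then N-(5-chloropyridin-2-yl)bis(trifluoromethanesulfonimide), −78 → 0 °C
Reagents that add atoms: N-(5-chloropyridin-2-yl)-1,1,1-trifluoro-N-[(trifluoromethyl)sulfonyl]methanesulfonamide, FC(F)(F)S(=O)(=O)N(c1ccc(Cl)cn1)S(=O)(=O)C(F)(F)F
Why: Methyllithium cleaves the Si–O bond of the silyl enol ether and releases the regiodefined lithium enolate, which does not equilibrate toward the silyloxy-bearing carbon at low temperature; O-sulfonylation gives the enol triflate with the double bond between the future C4 and C5.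

Step 6
Reactants: 10 (3S,6R)-3-(but-1-en-2-yl)-6-[(tert-butyldimethylsilyl)oxy]-3-methylcyclohex-1-en-1-yl trifluoromethanesulfonate
Product: 11 methyl (3S,6R)-3-(but-1-en-2-yl)-6-[(tert-butyldimethylsilyl)oxy]-3-methylcyclohex-1-ene-1-carboxylate
Conditions: CO (1 atm), Pd(OAc)2 (5 mol %), PPh3 (10 mol %), Et3N, MeOH/DMF, 50 °C
Reagents that add atoms: carbon monoxide, [C-]#[O+]; methanol, CO
Why: Palladium-catalysed alkoxycarbonylation of an enol triflate (oxidative addition, CO insertion, methanolysis); it installs C19 on C4 and makes C5 the β-carbon of an enoate.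

Step 7
Reactants: 11 methyl (3S,6R)-3-(but-1-en-2-yl)-6-[(tert-butyldimethylsilyl)oxy]-3-methylcyclohex-1-ene-1-carboxylate
Product: 12 methyl (3S,6R)-6-[(tert-butyldimethylsilyl)oxy]-3-methyl-3-propanoylcyclohex-1-ene-1-carboxylate
Conditions: O3, CH2Cl2/MeOH, −78 °C, stopped when 11 is consumed; then Me2S, −78 °C → rt
Reagents that add atoms: ozone, [O-][O+]=O
Why: Chemoselective ozonolysis; the electron-rich 1,1-disubstituted alkene reacts far faster with the electrophilic oxidant than the ester-conjugated ring alkene, and reductive work-up gives the C9 ethyl ketone.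

Step 8
Reactants: 12 methyl (3S,6R)-6-[(tert-butyldimethylsilyl)oxy]-3-methyl-3-propanoylcyclohex-1-ene-1-carboxylate; 13 prop-2-en-1-yl bromoacetate
Product: 15 prop-2-en-1-yl 4-[(1S,4R)-4-[(tert-butyldimethylsilyl)oxy]-3-(methoxycarbonyl)-1-methylcyclohex-2-en-1-yl]-3-methyl-4-oxobutanoate (both C8 epimers), via lithium enolate 14 (not isolated)
Conditions: LiN(iPr)2, THF, −78 °C; then 13, DMPU, −78 → −30 °C
Reagents that add atoms: none
Why: Ketone enolate alkylation (SN2) with an activated bromide; the ketone can enolise only toward C8 because C10 is quaternary and the enoate has no acidic hydrogen, so the C7–C8 bond forms at one position only. The configuration at C8 is not controlled and need not be.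

Step 9
Reactants: 15 prop-2-en-1-yl 4-[(1S,4R)-4-[(tert-butyldimethylsilyl)oxy]-3-(methoxycarbonyl)-1-methylcyclohex-2-en-1-yl]-3-methyl-4-oxobutanoate
Product: 16 4-[(1S,4R)-4-[(tert-butyldimethylsilyl)oxy]-3-(methoxycarbonyl)-1-methylcyclohex-2-en-1-yl]-3-methyl-4-oxobutanoic acid (both C8 epimers)
Conditions: Pd(PPh3)4 (3 mol %), morpholine, THF, rt
Reagents that add atoms: none
Why: Allyl ester cleavage through a π-allylpalladium complex with the amine as allyl acceptor (Tsuji–Trost type); the neutral conditions leave the silyl ether, the methyl ester and the ketone untouched.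

Step 10
Reactants: 16 4-[(1S,4R)-4-[(tert-butyldimethylsilyl)oxy]-3-(methoxycarbonyl)-1-methylcyclohex-2-en-1-yl]-3-methyl-4-oxobutanoic acid
Product: 17 Se-phenyl 4-[(1S,4R)-4-[(tert-butyldimethylsilyl)oxy]-3-(methoxycarbonyl)-1-methylcyclohex-2-en-1-yl]-3-methyl-4-oxobutaneselenoate (both C8 epimers)
Conditions: (PhSe)2, Bu3P, CH2Cl2, 0 °C → rt
Reagents that add atoms: diphenyl diselenide, c1ccccc1[Se][Se]c1ccccc1
Why: The phosphine and the diselenide form a selenophosphonium salt that activates the acid as an acyloxyphosphonium ion, which phenylselenolate then acylates; this is the standard neutral route to phenyl selenoesters.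

Step 11
Reactants: 17 Se-phenyl 4-[(1S,4R)-4-[(tert-butyldimethylsilyl)oxy]-3-(methoxycarbonyl)-1-methylcyclohex-2-en-1-yl]-3-methyl-4-oxobutaneselenoate
Product: 19 methyl 3α-[(tert-butyldimethylsilyl)oxy]-8α,10β-dimethyl-6,9-dioxo-5α-decalin-4α-carboxylate (trans-fused), via cyclised diketo ester 18 (not isolated)
Conditions: Bu3SnH (syringe pump), AIBN, benzene (0.005 M), 80 °C; then K2CO3, MeOH, rt
Reagents that add atoms: none
Why: Tributylstannyl radicals (from AIBN and Bu3SnH) abstract the phenylseleno group of 17 and leave the C6 acyl radical, a nucleophilic σ-radical that adds to C5, the β-carbon of the electron-poor C4 enoate; the ester-stabilised C4 radical then takes hydrogen from Bu3SnH and carries the chain. The closest known reaction type is the 6-exo conjugate cyclisation of acyl radicals made from phenyl selenoesters onto α,β-unsaturated esters. Ring B closes in the 6-exo-trig mode (atoms C6, C7, C8, C9, C10, C5); the 7-endo mode is ruled out by polarity because it would need attack at the ester-bearing C4. C5 and C4 are new stereocentres and C8 arrives as a mixture: C5 and C8 lie α to the C6 and C9 ketones and are equilibrated by K2CO3 in methanol to the chair–chair trans-fused diketone with an equatorial 8α-methyl, with the angular C20 methyl and the fixed C3 centre as reference. C4 settles with its ester equatorial, which is of no consequence because step 12 resets it. The step needs the cyclisation to outrun hydrogen transfer to the acyl radical and loss of CO: slow addition of the stannane at high dilution answers the first, and the second is slow because it would give a primary alkyl radical, while the quaternary C10 and the sp2 C9 in the tether bend the chain toward C5. Stannyl radicals leave the ketone, the silyl ether and the ester untouched.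

Step 12
Reactants: 19 methyl 3α-[(tert-butyldimethylsilyl)oxy]-8α,10β-dimethyl-6,9-dioxo-5α-decalin-4α-carboxylate
Product: 21 3α-[(tert-butyldimethylsilyl)oxy]-8α,10β-dimethyl-9-oxo-5α-decalin-19,6β-carbolactone (γ-lactone from the 4β carboxyl carbon C19 to O6; 4α-H), via hydroxy ester 20 (not isolated)
Conditions: NaBH4, MeOH/CH2Cl2, −40 → −20 °C; then NaOMe, MeOH, rt
Reagents that add atoms: none
Why: Borohydride reduces the C6 ketone, flanked by CH and CH2, much faster than the C9 ketone wedged between quaternary C10 and the methyl-bearing C8. Hydride enters from the α face because the β face is screened by the syn-axial C20 methyl, which gives the axial 6β-alcohol. Methoxide then epimerises C4 through the ester enolate, and only the 4β-ester, 1,3-diaxial to the 6β-oxygen, can lactonise, which drains the equilibrium.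

Step 13
Reactants: 21 3α-[(tert-butyldimethylsilyl)oxy]-8α,10β-dimethyl-9-oxo-5α-decalin-19,6β-carbolactone
Product: 23 3α-[(tert-butyldimethylsilyl)oxy]-8,10β-dimethyl-9-[(trifluoromethylsulfonyl)oxy]-5α-decal-8-ene-19,6β-carbolactone, via potassium enolate 22 (not isolated)
Conditions: KN(SiMe3)2, THF, −78 °C; then N-(5-chloropyridin-2-yl)bis(trifluoromethanesulfonimide), −78 → −20 °C
Reagents that add atoms: N-(5-chloropyridin-2-yl)-1,1,1-trifluoro-N-[(trifluoromethyl)sulfonyl]methanesulfonamide, FC(F)(F)S(=O)(=O)N(c1ccc(Cl)cn1)S(=O)(=O)C(F)(F)F
Why: The C9 ketone can enolise only toward C8, and its α-hydrogen is more acidic than the lactone α-hydrogen at C4, so one equivalent of base should give the C8=C9 enolate; O-sulfonylation fixes the tetrasubstituted double bond of the target.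

Step 14
Reactants: 23 3α-[(tert-butyldimethylsilyl)oxy]-8,10β-dimethyl-9-[(trifluoromethylsulfonyl)oxy]-5α-decal-8-ene-19,6β-carbolactone; 24 2-(2-bromoethyl)-2-methyl-1,3-dioxolane
Product: 26 3α-[(tert-butyldimethylsilyl)oxy]-13,13-(ethylenedioxy)-14,15,18-trinorlabd-8-en-19,6β-olide (4α-H), via alkylzinc bromide 25 (not isolated)
Conditions: 24, Zn dust (activated with 1,2-dibromoethane and Me3SiCl), LiCl, THF, 50 °C; then 23, Pd(OAc)2 (5 mol %), 2-dicyclohexylphosphino-2′,6′-dimethoxybiphenyl (10 mol %), THF/NMP, 60 °C
Reagents that add atoms: none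
Why: Negishi coupling of an alkenyl triflate with a primary alkylzinc halide; the electron-rich biaryl phosphine speeds oxidative addition and reductive elimination at the hindered carbon, and the organozinc tolerates the lactone and the ketal.

Step 15
Reactants: 26 3α-[(tert-butyldimethylsilyl)oxy]-13,13-(ethylenedioxy)-14,15,18-trinorlabd-8-en-19,6β-olide
Product: 28 3α-[(tert-butyldimethylsilyl)oxy]-13,13-(ethylenedioxy)-14,15-dinorlabd-8-en-19,6β-olide, via lithium enolate 27 (not isolated)
Conditions: LiN(iPr)2, THF, −78 °C; then MeI, DMPU, −78 → −40 °C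
Reagents that add atoms: iodomethane, CI
Why: Lactone enolate alkylation; C4–H is the only acidic hydrogen left, and the lactone bridge holds C19 on the β face, so iodomethane can only enter from the α face and the quaternary C4 forms with the C18 methyl α. The low temperature is meant to suppress β-elimination of the C3 silyloxy group.

Step 16
Reactants: 28 3α-[(tert-butyldimethylsilyl)oxy]-13,13-(ethylenedioxy)-14,15-dinorlabd-8-en-19,6β-olide
Product: 29 3α-[(tert-butyldimethylsilyl)oxy]-13,13-(ethylenedioxy)-14,15-dinorlabd-8-ene-6β,19-diol
Conditions: LiAlH4, THF, 0 → 65 °C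
Reagents that add atoms: none
Why: Hydride reduction of the hindered lactone to the primary C19 alcohol and the 6β-alcohol with retention at C6; the ketal, the silyl ether and the tetrasubstituted alkene are inert.

Step 17
Reactants: 29 3α-[(tert-butyldimethylsilyl)oxy]-13,13-(ethylenedioxy)-14,15-dinorlabd-8-ene-6β,19-diol
Product: 30 3α,6β,19-trihydroxy-14,15-dinorlabd-8-en-13-one
Conditions: HCl (1 M aq.), THF/MeOH, rt
Reagents that add atoms: water, O
Why: Acid-catalysed cleavage of the silyl ether and hydrolysis of the dioxolane in one operation; dilute acid at room temperature should not protonate the tetrasubstituted alkene.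

Step 18
Reactants: 30 3α,6β,19-trihydroxy-14,15-dinorlabd-8-en-13-one
Product: 31 6β-hydroxy-3α,19-bis(3-methylbutanoyloxy)-14,15-dinorlabd-8-en-13-one
Conditions: 3-methylbutanoic anhydride (2.3 equiv), DMAP (cat.), pyridine, CH2Cl2, 0 °C → rt
Reagents that add atoms: 3-methylbutanoic anhydride, CC(C)CC(=O)OC(=O)CC(C)C
Why: Nucleophile-catalysed acylation; the primary C19 hydroxyl and the axial 3α-hydroxyl (syn-axial only to hydrogens) should react, while the 6β-hydroxyl, syn-axial to both the C20 methyl and the C19 methylene like the 11β-hydroxyl of corticosteroids, should stay free when the anhydride is limited.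

Step 19
Reactants: 31 6β-hydroxy-3α,19-bis(3-methylbutanoyloxy)-14,15-dinorlabd-8-en-13-one
Product: 32 prop-2-en-1-yl 6β-hydroxy-3α,19-bis(3-methylbutanoyloxy)labda-8,13E-dien-15-oate
Conditions: allyl 2-(diethoxyphosphoryl)acetate, NaH (phosphonate in slight excess over base), THF, 0 → 45 °C
Reagents that add atoms: prop-2-en-1-yl 2-(diethoxyphosphoryl)acetate, C=CCOC(=O)CP(=O)(OCC)OCC
Why: Horner–Wadsworth–Emmons olefination of a methyl ketone; the E isomer (C12 trans to C15) is expected to predominate and the Z isomer is removed by chromatography. Keeping the phosphonate in excess over the base leaves the 6β-hydroxyl protonated, so that it cannot take over the C19 acyl group.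

Step 20
Reactants: 32 prop-2-en-1-yl 6β-hydroxy-3α,19-bis(3-methylbutanoyloxy)labda-8,13E-dien-15-oate
Product: 33 6β-hydroxy-3α,19-bis(3-methylbutanoyloxy)labda-8,13E-dien-15-oic acid (CNP0333611.1)
Conditions: Pd(PPh3)4 (5 mol %), morpholine, THF, rt; dilute citric acid wash
Reagents that add atoms: none
Why: Allyl ester cleavage through a π-allylpalladium complex with morpholine as acceptor; the neutral conditions should preserve both isovalerates, the hindered alcohol and the alkene geometry.

## Compound list

1 | 3-methylcyclohex-2-en-1-one | CC1=CC(=O)CCC1 | starting material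
2 | racemic 6-acetoxy-3-methylcyclohex-2-en-1-one | CC1=CC(=O)C(OC(C)=O)CC1 | intermediate
3 | (R)-6-hydroxy-3-methylcyclohex-2-en-1-one | CC1=CC(=O)[C@H](O)CC1 | intermediate
4 | (R)-6-[(tert-butyldimethylsilyl)oxy]-3-methylcyclohex-2-en-1-one | CC1=CC(=O)[C@H](O[Si](C)(C)C(C)(C)C)CC1 | intermediate
5 | but-1-yne | CCC#C | starting material
6 | (but-1-en-2-yl)bis(2-methylpropyl)alane | CCC(=C)[Al](CC(C)C)CC(C)C | intermediate (not isolated)
7 | diisobutylaluminium (3S,6R)-3-(but-1-en-2-yl)-6-[(tert-butyldimethylsilyl)oxy]-3-methylcyclohex-1-en-1-olate | CCC(=C)[C@@]1(C)CC[C@@H](O[Si](C)(C)C(C)(C)C)C(O[Al](CC(C)C)CC(C)C)=C1 | intermediate (not isolated)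
8 | (3S,6R)-3-(but-1-en-2-yl)-6-[(tert-butyldimethylsilyl)oxy]-3-methyl-1-[(triethylsilyl)oxy]cyclohex-1-ene | CCC(=C)[C@@]1(C)CC[C@@H](O[Si](C)(C)C(C)(C)C)C(O[Si](CC)(CC)CC)=C1 | intermediate
9 | lithium (3S,6R)-3-(but-1-en-2-yl)-6-[(tert-butyldimethylsilyl)oxy]-3-methylcyclohex-1-en-1-olate | CCC(=C)[C@@]1(C)CC[C@@H](O[Si](C)(C)C(C)(C)C)C(O[Li])=C1 | intermediate (not isolated)
10 | (3S,6R)-3-(but-1-en-2-yl)-6-[(tert-butyldimethylsilyl)oxy]-3-methylcyclohex-1-en-1-yl trifluoromethanesulfonate | CCC(=C)[C@@]1(C)CC[C@@H](O[Si](C)(C)C(C)(C)C)C(OS(=O)(=O)C(F)(F)F)=C1 | intermediate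
11 | methyl (3S,6R)-3-(but-1-en-2-yl)-6-[(tert-butyldimethylsilyl)oxy]-3-methylcyclohex-1-ene-1-carboxylate | CCC(=C)[C@@]1(C)CC[C@@H](O[Si](C)(C)C(C)(C)C)C(C(=O)OC)=C1 | intermediate
12 | methyl (3S,6R)-6-[(tert-butyldimethylsilyl)oxy]-3-methyl-3-propanoylcyclohex-1-ene-1-carboxylate | CCC(=O)[C@@]1(C)CC[C@@H](O[Si](C)(C)C(C)(C)C)C(C(=O)OC)=C1 | intermediate
13 | prop-2-en-1-yl bromoacetate | C=CCOC(=O)CBr | starting material
14 | lithium enolate of 12 (C8=C9–OLi) | CC=C(O[Li])[C@@]1(C)CC[C@@H](O[Si](C)(C)C(C)(C)C)C(C(=O)OC)=C1 | intermediate (not isolated)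
15 | prop-2-en-1-yl 4-[(1S,4R)-4-[(tert-butyldimethylsilyl)oxy]-3-(methoxycarbonyl)-1-methylcyclohex-2-en-1-yl]-3-methyl-4-oxobutanoate, C8 epimers | CC(CC(=O)OCC=C)C(=O)[C@@]1(C)CC[C@@H](O[Si](C)(C)C(C)(C)C)C(C(=O)OC)=C1 | intermediate
16 | 4-[(1S,4R)-4-[(tert-butyldimethylsilyl)oxy]-3-(methoxycarbonyl)-1-methylcyclohex-2-en-1-yl]-3-methyl-4-oxobutanoic acid, C8 epimers | CC(CC(=O)O)C(=O)[C@@]1(C)CC[C@@H](O[Si](C)(C)C(C)(C)C)C(C(=O)OC)=C1 | intermediate
17 | Se-phenyl 4-[(1S,4R)-4-[(tert-butyldimethylsilyl)oxy]-3-(methoxycarbonyl)-1-methylcyclohex-2-en-1-yl]-3-methyl-4-oxobutaneselenoate, C8 epimers (key-step precursor) | CC(CC(=O)[Se]c1ccccc1)C(=O)[C@@]2(C)CC[C@@H](O[Si](C)(C)C(C)(C)C)C(C(=O)OC)=C2 | intermediate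
18 | methyl 3α-[(tert-butyldimethylsilyl)oxy]-8,10β-dimethyl-6,9-dioxodecalin-4-carboxylate, stereoisomers at C4, C5 and C8 | CC1C(=O)[C@@]2(C)CC[C@@H](O[Si](C)(C)C(C)(C)C)C(C(=O)OC)C2C(=O)C1 | intermediate (not isolated)
19 | methyl 3α-[(tert-butyldimethylsilyl)oxy]-8α,10β-dimethyl-6,9-dioxo-5α-decalin-4α-carboxylate (key-step product) | C[C@H]1C(=O)[C@@]2(C)CC[C@@H](O[Si](C)(C)C(C)(C)C)[C@@H](C(=O)OC)[C@@H]2C(=O)C1 | intermediate
20 | methyl 3α-[(tert-butyldimethylsilyl)oxy]-6β-hydroxy-8α,10β-dimethyl-9-oxo-5α-decalin-4α-carboxylate | C[C@H]1C(=O)[C@@]2(C)CC[C@@H](O[Si](C)(C)C(C)(C)C)[C@@H](C(=O)OC)[C@@H]2[C@H](O)C1 | intermediate (not isolated)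
21 | 3α-[(tert-butyldimethylsilyl)oxy]-8α,10β-dimethyl-9-oxo-5α-decalin-19,6β-carbolactone (4α-H) | C[C@H]1C(=O)[C@@]2(C)CC[C@@H](O[Si](C)(C)C(C)(C)C)[C@@H]3C(=O)O[C@H](C1)[C@H]23 | intermediate
22 | potassium enolate of 21 (C8=C9–OK) | CC1=C(O[K])[C@@]2(C)CC[C@@H](O[Si](C)(C)C(C)(C)C)[C@@H]3C(=O)O[C@H](C1)[C@H]23 | intermediate (not isolated)
23 | 3α-[(tert-butyldimethylsilyl)oxy]-8,10β-dimethyl-9-[(trifluoromethylsulfonyl)oxy]-5α-decal-8-ene-19,6β-carbolactone (4α-H) | CC1=C(OS(=O)(=O)C(F)(F)F)[C@@]2(C)CC[C@@H](O[Si](C)(C)C(C)(C)C)[C@@H]3C(=O)O[C@H](C1)[C@H]23 | intermediate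
24 | 2-(2-bromoethyl)-2-methyl-1,3-dioxolane | CC1(CCBr)OCCO1 | starting material
25 | [2-(2-methyl-1,3-dioxolan-2-yl)ethyl]zinc bromide | CC1(CC[Zn]Br)OCCO1 | intermediate (not isolated)
26 | 3α-[(tert-butyldimethylsilyl)oxy]-13,13-(ethylenedioxy)-14,15,18-trinorlabd-8-en-19,6β-olide (4α-H) | CC1=C(CCC4(C)OCCO4)[C@@]2(C)CC[C@@H](O[Si](C)(C)C(C)(C)C)[C@@H]3C(=O)O[C@H](C1)[C@H]23 | intermediate
27 | lithium enolate of 26 (C4=C19–OLi) | CC1=C(CCC4(C)OCCO4)[C@@]2(C)CC[C@@H](O[Si](C)(C)C(C)(C)C)C3=C(O[Li])O[C@H](C1)[C@H]23 | intermediate (not isolated)
28 | 3α-[(tert-butyldimethylsilyl)oxy]-13,13-(ethylenedioxy)-14,15-dinorlabd-8-en-19,6β-olide | CC1=C(CCC4(C)OCCO4)[C@@]2(C)CC[C@@H](O[Si](C)(C)C(C)(C)C)[C@]3(C)C(=O)O[C@H](C1)[C@H]23 | intermediate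
29 | 3α-[(tert-butyldimethylsilyl)oxy]-13,13-(ethylenedioxy)-14,15-dinorlabd-8-ene-6β,19-diol | CC1=C(CCC3(C)OCCO3)[C@@]2(C)CC[C@@H](O[Si](C)(C)C(C)(C)C)[C@](C)(CO)[C@@H]2[C@H](O)C1 | intermediate
30 | 3α,6β,19-trihydroxy-14,15-dinorlabd-8-en-13-one | CC1=C(CCC(C)=O)[C@@]2(C)CC[C@@H](O)[C@](C)(CO)[C@@H]2[C@H](O)C1 | intermediate
31 | 6β-hydroxy-3α,19-bis(3-methylbutanoyloxy)-14,15-dinorlabd-8-en-13-one | CC1=C(CCC(C)=O)[C@@]2(C)CC[C@@H](OC(=O)CC(C)C)[C@](C)(COC(=O)CC(C)C)[C@@H]2[C@H](O)C1 | intermediate
32 | prop-2-en-1-yl 6β-hydroxy-3α,19-bis(3-methylbutanoyloxy)labda-8,13E-dien-15-oate | CC1=C(CC/C(C)=C/C(=O)OCC=C)[C@@]2(C)CC[C@@H](OC(=O)CC(C)C)[C@](C)(COC(=O)CC(C)C)[C@@H]2[C@H](O)C1 | intermediate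
33 | 6β-hydroxy-3α,19-bis(3-methylbutanoyloxy)labda-8,13E-dien-15-oic acid (CNP0333611.1) | CC1=C(CC/C(C)=C/C(=O)O)[C@@]2(C)CC[C@@H](OC(=O)CC(C)C)[C@](C)(COC(=O)CC(C)C)[C@@H]2[C@H](O)C1 | target

## Step count and least certain steps

Total step count: 20. Longest linear sequence: 20 steps (1 → 33). Compounds 5, 13 and 24 enter without steps of their own.

**Step 11 (key step).** The most likely failure is hydrogen transfer to the acyl radical before ring closure, or loss of CO followed by 5-exo closure of the C7 radical, because attack at C5 is slowed by the adjacent quaternary C10. The angular methyl group also lowers the trans preference, so the equilibration may leave cis-fused material that has to be recycled through the same base treatment. Fallback: setting out from 17, Bu3SnH with Pd(PPh3)4 and no initiator reduces the selenoester to the γ-keto aldehyde methyl (3S,6R)-6-[(tert-butyldimethylsilyl)oxy]-3-methyl-3-(2-methyl-4-oxobutanoyl)cyclohex-1-ene-1-carboxylate F1. A triazolium-derived carbene then turns the aldehyde into an acyl-anion equivalent that adds to C5 in an intramolecular Stetter reaction. This closes the same C5–C6 bond by a polar path and comes back to the route at 18, which is equilibrated to 19 as before.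

**Step 14.** Oxidative addition and transmetallation at the tetrasubstituted triflate next to quaternary C10 may be slow, so that β-hydride elimination from the alkylpalladium or cleavage of the triflate back to the ketone takes over. Fallback: setting out from 23, the Grignard reagent [2-(2-methyl-1,3-dioxolan-2-yl)ethyl]magnesium bromide F2, made from 24 and Mg, is coupled under Fe(acac)3 catalysis in THF/NMP at −20 °C. This Kumada-type coupling does not pass through a palladium alkyl and is fast enough at low temperature to spare the lactone. It comes back to the route at 26.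

**Step 12.** The hydroxy ester must invert at C4 before it can close. Enolisation of the ester in methoxide is slow, and the axial 3α-silyloxy group is aligned with the enolate for E1cB loss, so elimination may compete with epimerisation. Partial reduction at C9 is the second risk. Fallback: setting out from 20, isolated after the borohydride stage, LiOH saponification gives the hydroxy acid 3α-[(tert-butyldimethylsilyl)oxy]-6β-hydroxy-8α,10β-dimethyl-9-oxo-5α-decalin-4α-carboxylic acid F3. Under Yamaguchi lactonisation conditions (2,4,6-trichlorobenzoyl chloride, Et3N, then DMAP, toluene, 80 °C) the hindered mixed anhydride is expected to lose the acylating group through the ketene, which makes C4 planar without an enolate that could expel the silyloxy group. The 6β-hydroxyl then adds to the ketene from the β face, and the path comes back to the route at 21.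

**Step 15.** Methylation on the α face next to the axial silyloxy group may be slow, which leaves the lactone enolate time to eliminate silanolate on warming. Fallback: setting out from 26, Bu4NF removes the silyl group to give the β-hydroxy lactone 13,13-(ethylenedioxy)-3α-hydroxy-14,15,18-trinorlabd-8-en-19,6β-olide F4. Two equivalents of LiN(iPr)2 and iodomethane then methylate the alkoxide–enolate dianion (Fráter–Seebach type), which cannot eliminate and is less crowded, giving 13,13-(ethylenedioxy)-3α-hydroxy-14,15-dinorlabd-8-en-19,6β-olide F5. LiAlH4 gives the triol 13,13-(ethylenedioxy)-14,15-dinorlabd-8-ene-3α,6β,19-triol F6, and aqueous HCl comes back to the route at 30.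

**Step 4.** The resident C6 stereocentre may oppose the catalyst and erode facial selectivity, or slow addition to the oxygenated enone may let isobutyl or hydride transfer compete. Fallback: setting out from 1, the substrate on which this conjugate addition is best known, the same alane and catalyst give (S)-3-(but-1-en-2-yl)-3-methylcyclohexan-1-one F7. L-Proline-catalysed α-aminoxylation with nitrosobenzene, which enolises away from the quaternary carbon and is expected to give the 2R centre by the usual enamine model, affords (2R,5S)-5-(but-1-en-2-yl)-5-methyl-2-[(phenylamino)oxy]cyclohexan-1-one F8. CuSO4 in methanol cleaves the N–O bond to (2R,5S)-5-(but-1-en-2-yl)-2-hydroxy-5-methylcyclohexan-1-one F9, and TBSCl with imidazole gives (2R,5S)-5-(but-1-en-2-yl)-2-[(tert-butyldimethylsilyl)oxy]-5-methylcyclohexan-1-one F10. Kinetic deprotonation with KN(SiMe3)2 at the methylene next to the quaternary carbon (the other α-hydrogen is shielded by the silyloxy group), followed by the N-aryl triflimide, comes back to the route at 10.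

## Further compounds

F1 | step 11 | methyl (3S,6R)-6-[(tert-butyldimethylsilyl)oxy]-3-methyl-3-(2-methyl-4-oxobutanoyl)cyclohex-1-ene-1-carboxylate, C8 epimers | CC(CC=O)C(=O)[C@@]1(C)CC[C@@H](O[Si](C)(C)C(C)(C)C)C(C(=O)OC)=C1
F2 | step 14 | [2-(2-methyl-1,3-dioxolan-2-yl)ethyl]magnesium bromide | CC1(CC[Mg]Br)OCCO1
F3 | step 12 | 3α-[(tert-butyldimethylsilyl)oxy]-6β-hydroxy-8α,10β-dimethyl-9-oxo-5α-decalin-4α-carboxylic acid | C[C@H]1C(=O)[C@@]2(C)CC[C@@H](O[Si](C)(C)C(C)(C)C)[C@@H](C(=O)O)[C@@H]2[C@H](O)C1
F4 | step 15 | 13,13-(ethylenedioxy)-3α-hydroxy-14,15,18-trinorlabd-8-en-19,6β-olide (4α-H) | CC1=C(CCC4(C)OCCO4)[C@@]2(C)CC[C@@H](O)[C@@H]3C(=O)O[C@H](C1)[C@H]23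
F5 | step 15 | 13,13-(ethylenedioxy)-3α-hydroxy-14,15-dinorlabd-8-en-19,6β-olide | CC1=C(CCC4(C)OCCO4)[C@@]2(C)CC[C@@H](O)[C@]3(C)C(=O)O[C@H](C1)[C@H]23
F6 | step 15 | 13,13-(ethylenedioxy)-14,15-dinorlabd-8-ene-3α,6β,19-triol | CC1=C(CCC3(C)OCCO3)[C@@]2(C)CC[C@@H](O)[C@](C)(CO)[C@@H]2[C@H](O)C1
F7 | step 4 | (S)-3-(but-1-en-2-yl)-3-methylcyclohexan-1-one | CCC(=C)[C@@]1(C)CCCC(=O)C1
F8 | step 4 | (2R,5S)-5-(but-1-en-2-yl)-5-methyl-2-[(phenylamino)oxy]cyclohexan-1-one | CCC(=C)[C@@]1(C)CC[C@@H](ONc2ccccc2)C(=O)C1
F9 | step 4 | (2R,5S)-5-(but-1-en-2-yl)-2-hydroxy-5-methylcyclohexan-1-one | CCC(=C)[C@@]1(C)CC[C@@H](O)C(=O)C1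
F10 | step 4 | (2R,5S)-5-(but-1-en-2-yl)-2-[(tert-butyldimethylsilyl)oxy]-5-methylcyclohexan-1-one | CCC(=C)[C@@]1(C)CC[C@@H](O[Si](C)(C)C(C)(C)C)C(=O)C1
A1 | alternative 1 | (E)-penta-1,3-diene | C/C=C/C=C
A2 | alternative 1 | 2,6-dimethyl-1,4-benzoquinone | CC1=CC(=O)C=C(C)C1=O
A3 | alternative 1 | cis-fused endo adduct, 4,8,10-trimethyldecalin-2,7-diene-6,9-dione (labdane numbering) | CC1=CC(=O)[C@@H]2[C@H](C)C=CC[C@]2(C)C1=O
A4 | alternative 2 | 3α-[(tert-butyldimethylsilyl)oxy]-13,13-(ethylenedioxy)-14,15-dinorlabda-1,8-dien-19,6β-olide | CC1=C(CCC3(C)OCCO3)[C@@]2(C)C=C[C@@H](O[Si](C)(C)C(C)(C)C)[C@](C)(C(=O)O5)[C@@H]2[C@H]5C1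
A5 | alternative 3 | 3α-[(tert-butyldimethylsilyl)oxy]-9-iodo-4β-{[(4-methoxyphenyl)methoxy]methyl}-4α,8,10β-trimethyl-5α-decal-8-en-6-one (labdane numbering) | CC1=C(I)[C@@]2(C)CC[C@@H](O[Si](C)(C)C(C)(C)C)[C@](C)(COCc3ccc(OC)cc3)[C@@H]2C(=O)C1
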